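**Conventions and assumption**

- Eremophilane numbering is used throughout. β is the face of the C14 methyl on C5. A name without a descriptor at C4, C5 or C7 has the C4 and C5 methyl groups and the C7 isopropenyl group β, as in the target.
- Assumption: (S)-BINAP is written for step 6 on the assumption that it selects the ring alkene leading to (4aS,8aS)-13; should the antipode predominate, (R)-BINAP is used and nothing else changes.

## Analysis of the target

The target 30 is a 10βH-eremophilane: a cis-fused decalin (ring A: C1–C5 and C10; ring B: C5–C10) with a C8 ketone, a senecioate on O3 and an angelate on O9. Its six stereocentres are (3R,4R,5R,7R,9R,10S): the C14 methyl on the quaternary C5, the C15 methyl on C4, H10, the C9 acyloxy group and the C7 isopropenyl group are all β, and only the C3 acyloxy group is α. In the chair–chair conformer with C14 axial on ring A, the substituents at C3, C4, C7 and C9 are all equatorial, so the configurations at C7 and C9 (each next to the C8 carbonyl) are the thermodynamically preferred ones, whereas C5 and C10 must be set absolutely. The sensitive groups are the angelate (Z to E isomerisation by nucleophiles, acid or heat), the β,γ-unsaturated ketone (the isopropenyl double bond can move into conjugation through the epimerisable C7) and the α-acyloxy ketone at C8/C9. The difficulty lies in the vicinal cis-dimethyl pair at C4/C5 with its quaternary centre, a cis ring fusion of defined absolute sense, and three oxygens with two different unsaturated acyl groups. The strategy rests on reading C5 and C10 as part of a 1-methylcyclohexa-2,5-dien-1-yl unit: C5 is its prochiral quaternary carbon, ring B is the diene ring itself, and ring A is closed onto one of the two enantiotopic alkenes through the C1–C10 bond.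

## Retrosynthetic reasoning

**C9–O acyl bond (30 ⇒ 27 + 28).** The angelate is the most fragile group, so it is attached last, through the mixed anhydride 29 under conditions free of nucleophilic catalysts. The forward step must acylate a secondary α-ketol without isomerising the Z alkene or disturbing C7.

**O–Si bond (27 ⇒ 26).** The C9 hydroxyl is carried as a triethylsilyl ether through iodination, cross-coupling and conjugate reduction, and is released under buffered fluoride.

**C6–H and C7–H (26 ⇒ 25).** The saturated ketone comes from conjugate reduction of the C6=C7 enone. C7 is created by protonation of the resulting dienolate, which has to occur at the α carbon so that the isopropenyl group stays unconjugated.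

**C7–C11 (25 ⇒ 23 + 24, then 23 ⇒ 22 ⇒ 21).** The isopropenyl group is cut off at the enone α carbon; forward, α-iodination and cross-coupling with boronate 24 install it. Placing this disconnection late keeps the isopropenyl alkene away from every oxidation.

**C8=O and the C8–O/C9–O bonds (21 ⇒ 20 ⇒ 19).** The α-hydroxy enone is traced to the ring B diene of 19: cis-dihydroxylation of C8=C9 from the β face sets the C9 oxygen, and oxidation of the allylic C8 hydroxyl gives the enone that the C7 chemistry needs.

**C3–O (19 ⇒ 17 + 18, then 17 ⇒ 16 ⇒ 15).** The 3α ester is cut with inversion. Hydride is expected to reach the C3 ketone only from the α face, giving the 3β alcohol 17, so an esterification with inversion delivers the senecioate directly. The ketone 16 comes from conjugate reduction of the ring A enone of 15.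

**C4–C15 (15 ⇒ 13 + 2).** The methyl group is removed from the α′ position of the ring A enone; forward, the dienolate 14 is methylated on the face that makes C15 cis to C14. This is done directly after ring formation, while C4 is the only position that can be enolised kinetically.

**C1–C10 (13 ⇒ 12), the key disconnection.** Cutting this bond opens ring A and turns the two ring-fusion stereocentres into one prochiral quaternary carbon of an achiral cyclohexadiene. No other ring bond does this: a cut at C5 would forfeit the symmetry, and a cut inside ring B would leave the quaternary centre to be made separately. Forward, an enantioselective intramolecular Heck reaction must choose one of two enantiotopic alkenes and leave a ring A enone (handle for C3 and C4) and a ring B diene (handle for C7, C8 and C9).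

**C1–I/C2–H and C2–C3 (12 ⇒ 11 ⇒ 9 + 10).** The (Z)-β-iodoenone comes from anti hydroiodination of ynone 11, and the ynone from acylation of the acetylide 10 by amide 9.

**C4 insertion (9 ⇒ 6 ⇒ 3, with 4 and 7).** The amide is the one-carbon homologue of acid 3. Arndt–Eistert homologation through 5, 6 and ketene 8 inserts C4 without any substitution at the neopentyl position.

**C5–C14 (3 ⇒ 1 + 2).** Birch reductive methylation of benzoic acid 1 creates the quaternary carbon and the skipped diene in one step.

## Alternatives that were turned down

**Alternative 1: enzymatic cyclisation, then oxidative tailoring.**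
- Disconnection: both rings at once (C6–C7 and C5–C10, with C14 moving from C10 to C5), back to farnesyl diphosphate A1.
- Forward key step: aristolochene synthase folds A1 into (+)-aristolochene A2.
- For: the whole C15 skeleton, the C4/C5 cis-dimethyl pair in the correct absolute configuration and the isopropenyl group arrive in one protecting-group-free step. On skeleton step count and on the C4/C5 problem it is clearly stronger than the chosen route.
- Against: A2 is a hydrocarbon with a C9=C10 alkene and the isopropenyl group on the face opposite to C14. C8 (allylic) and C9/C10 (alkene) can be addressed, and C7 could be epimerised through a C8 ketone. C3, however, is an unactivated methylene with no neighbouring handle, so its site- and face-selective hydroxylation would need a second, engineered enzyme.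
- Comparison: the chosen strategy leaves the key step with a carbonyl at C3 and a diene across C6–C9, so every oxygen of the target has a functional handle.

**Alternative 2: anionic oxy-Cope rearrangement of a bridged carbinol.**
- Disconnection: C5–C6, unfolding the cis-decalin to 3,3-dimethoxy-5,6-dimethyl-2-vinylbicyclo[2.2.2]oct-5-en-2-ol A3.
- Forward key step: the potassium alkoxide of A3 undergoes a [3,3] shift in which C5–C6 forms while the bond between the carbinol carbon C8 and the bridgehead C3 breaks. Protonation of the enolate gives 9,9-dimethoxy-11,12,13-trinor-10βH-eremophil-3-en-8-one A4.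
- For: the rigid bicycle guarantees the cis fusion and the quaternary C5. C8 and C9 arrive oxygenated and already differentiated, with no site selection between two alkenes. The C3=C4 alkene bearing C15 can be hydroborated so that O3 and H4 enter on one face, giving the trans O3/C15 relation in a single step. On ring A stereocontrol and on C8/C9 regiochemistry it is stronger than the chosen route.
- Against: A3 comes from a cycloaddition of a dearomatised phenol and is racemic unless an auxiliary or a resolution is added. The ketal must be unveiled and reduced to the 9β alcohol beside the C8 ketone. The isopropenyl group still has to be brought to C7 next to a ketone, with the same C7 issues as here.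
- Comparison: the step count after the key step is similar. The chosen strategy offers catalytic absolute stereocontrol in the ring-forming step from an achiral five-step precursor.

**Alternative 3: chiral-pool enone plus silyloxydiene annulation.**
- Disconnection: ring A through C4–C5 and C1–C10, back to (S)-3-methyl-5-(prop-1-en-2-yl)cyclohex-2-en-1-one A5 and (Z)-3-(tert-butyldimethylsilyloxy)penta-1,3-diene A6.
- Forward key step: a Lewis-acid-promoted [4+2] annulation gives 3-(tert-butyldimethylsilyloxy)-4-epi-10βH-eremophila-2,11-dien-9-one A7.
- For: it is convergent; all fifteen carbons, the absolute configuration and the C7 isopropenyl group in its final configuration are present in A7. On convergence and on C7 (here dependent on a late protonation) it is stronger.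
- Against: the dienophile carbon C5 is the methyl-bearing β carbon of an enone, so it is poorly reactive and needs Lewis acids that the acid-labile A6 barely tolerates. The cycloaddition puts C15 trans to C14, so C4 must be epimerised through the C3 ketone. The carbonyl sits at C9, so the C8/C9 pattern has to be inverted by a 1,2-carbonyl transposition beside the epimerisable C7. The isopropenyl alkene must survive every later oxidation.
- Comparison: the chosen strategy places the oxygens at C8 and C9 directly and introduces the isopropenyl group only after all oxidations.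

Key step: step 6

## Route

Step 1
Reactants: 1 benzoic acid; 2 iodomethane
Product: 3 1-methylcyclohexa-2,5-diene-1-carboxylic acid
Conditions: Li, NH3(l)/THF, −78 °C; then MeI, −78 °C to rt; aq. HCl work-up
Reagents that add atoms: iodomethane, CI
Why: Birch reductive alkylation: two-electron reduction of the benzoate gives the carboxylate-stabilised cyclohexadienyl anion, which iodomethane alkylates at the ipso carbon. This creates the quaternary C5 with C14 and leaves the two enantiotopic alkenes and the C8 methylene.

Step 2
Reactants: 3 1-methylcyclohexa-2,5-diene-1-carboxylic acid; 4 (trimethylsilyl)diazomethane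
Product: 6 2-diazo-1-(1-methylcyclohexa-2,5-dien-1-yl)ethan-1-one, via acid chloride 5 (not isolated)
Conditions: (COCl)2, cat. DMF, CH2Cl2, 0 °C to rt; evaporate; then Me3SiCHN2, MeCN–THF, 0 °C to rt
Reagents that add atoms: (trimethylsilyl)diazomethane, C[Si](C)(C)C=[N+]=[N-]
Why: First half of the Arndt–Eistert homologation: acid chloride formation and C-acylation of the diazoalkane with loss of the silyl group. The quaternary α carbon rules out ketene formation from the acid chloride.

Step 3
Reactants: 6 2-diazo-1-(1-methylcyclohexa-2,5-dien-1-yl)ethan-1-one; 7 N,O-dimethylhydroxylamine hydrochloride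
Product: 9 N-methoxy-N-methyl-2-(1-methylcyclohexa-2,5-dien-1-yl)acetamide, via ketene 8 (not isolated)
Conditions: hν (medium-pressure Hg lamp, Pyrex filter), MeNH(OMe)·HCl, Et3N, THF, rt
Reagents that add atoms: N,O-dimethylhydroxylamine hydrochloride, CNOC.Cl
Why: Photochemical Wolff rearrangement: loss of N2 with 1,2-shift of the quaternary carbon gives ketene 8, which the hydroxylamine traps as the Weinreb amide, so C4 is inserted between C5 and C3. The skipped diene does not absorb at the wavelengths passed by Pyrex.

Step 4
Reactants: 9 N-methoxy-N-methyl-2-(1-methylcyclohexa-2,5-dien-1-yl)acetamide; 10 ethynylmagnesium bromide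
Product: 11 1-(1-methylcyclohexa-2,5-dien-1-yl)but-3-yn-2-one
Conditions: HC≡CMgBr, THF, 0 °C to rt; inverse quench into cold aq. NaHSO4
Reagents that add atoms: ethynylmagnesium bromide, C#C[Mg]Br
Why: Weinreb ketone synthesis: the chelated tetrahedral adduct stops at the ketone stage. The cold acidic quench keeps the liberated amine from adding to the ynone.

Step 5
Reactants: 11 1-(1-methylcyclohexa-2,5-dien-1-yl)but-3-yn-2-one
Product: 12 (Z)-4-iodo-1-(1-methylcyclohexa-2,5-dien-1-yl)but-3-en-2-one
Conditions: NaI, AcOH, rt, dark; used promptly
Reagents that add atoms: sodium iodide, [Na+].[I-]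
Why: Conjugate hydroiodination of the ynone: iodide adds at C1 and the allenol is protonated anti, so the kinetic (Z)-β-iodoenone results. Z is the only geometry in which C1 can reach the ring.

Step 6
Reactants: 12 (Z)-4-iodo-1-(1-methylcyclohexa-2,5-dien-1-yl)but-3-en-2-one
Product: 13 (4aS,8aS)-8a-methyl-1,8a-dihydronaphthalen-2(4aH)-one (cis-fused; ring A enone C1=C2–C3=O, ring B diene C6=C7–C8=C9)
Conditions: Pd(OAc)2 (10 mol %), (S)-BINAP (20 mol %), Ag3PO4 (2 equiv), NMP, 60 °C
Reagents that add atoms: none
Why: Pd(OAc)2 and (S)-BINAP give zerovalent palladium, which inserts into the C1–I bond with retention of the Z geometry; Ag3PO4 removes iodide and takes up the proton, so a cationic alkenylpalladium complex with both phosphorus atoms bound carries the reaction. One of the two enantiotopic ring alkenes coordinates and undergoes syn carbopalladation, C1 bonding to C10 and palladium to C9; this closes ring A in the 6-exo-trig mode, the 7-endo alternative (C1 to C9) being disfavoured by the four-atom tether. Syn β-hydride elimination can only use a hydrogen of the C8 methylene, because H10 is anti to palladium, and it leaves the conjugated C6=C7–C8=C9 diene of ring B. The closest known reaction type is the asymmetric intramolecular Heck desymmetrisation of 1-substituted cyclohexa-2,5-dienes carrying (Z)-alkenyl halide tethers, which gives cis-decalins with Pd(OAc)2, BINAP and Ag2CO3 or Ag3PO4. C10 is set relative to C5 by the tether: C1 can reach C10 only on the face of ring B that carries C4, so H10 ends cis to C14 (cis fusion). The absolute configuration of both centres (5S,10S in 13, which become 5R,10S in 30 by a change of priorities only) is fixed by which alkene the chiral bisphosphine pocket selects. The step needs enantiotopic-group selection (ligand kept bidentate by the silver salt), retention of the Z alkene (cyclisation faster than Z/E isomerisation) and a product that is not enolised toward C10 (weak insoluble base, moderate temperature).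

Step 7
Reactants: 13 (4aS,8aS)-8a-methyl-1,8a-dihydronaphthalen-2(4aH)-one; 2 iodomethane
Product: 15 (1R,4aS,8aS)-1,8a-dimethyl-1,8a-dihydronaphthalen-2(4aH)-one (11,12,13-trinor-10βH-eremophila-1,6,8-trien-3-one), via lithium dienolate 14 (not isolated)
Conditions: LiN(iPr)2, THF, −78 °C; then MeI, −78 to −40 °C
Reagents that add atoms: iodomethane, CI
Why: Kinetic deprotonation of the enone at the α′ carbon C4 (not at the γ hydrogen on C10) gives the cross-conjugated dienolate 14, which is C-methylated. Iodomethane should enter on the convex β face of the folded cis-bicycle, anti to the pseudoaxial C5–C6 bond, which puts C15 cis to C14 (4R).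

Step 8
Reactants: 15 11,12,13-trinor-10βH-eremophila-1,6,8-trien-3-one
Product: 16 11,12,13-trinor-10βH-eremophila-6,8-dien-3-one
Conditions: [(Ph3P)CuH]6, H2O (degassed), PhMe, rt
Reagents that add atoms: none
Why: Conjugate reduction: hydride adds to C1 of the enone and water protonates the enolate at C2. The unactivated ring B diene is inert, and no base is present that could epimerise C4 or C10.

Step 9
Reactants: 16 11,12,13-trinor-10βH-eremophila-6,8-dien-3-one
Product: 17 11,12,13-trinor-10βH-eremophila-6,8-dien-3β-ol
Conditions: LiBH(s-Bu)3, THF, −78 to 0 °C; aq. NH4Cl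
Reagents that add atoms: none
Why: Ketone reduction by a bulky borohydride from the α face, the β face being covered by C15 and, 1,3-diaxially, by C14. This should give the 3β (axial, 3S) alcohol, which is chosen so that the next step can invert it.

Step 10
Reactants: 17 11,12,13-trinor-10βH-eremophila-6,8-dien-3β-ol; 18 3-methylbut-2-enoic acid (senecioic acid)
Product: 19 11,12,13-trinor-10βH-eremophila-6,8-dien-3α-yl 3-methylbut-2-enoate
Conditions: PPh3 and DIAD premixed at 0 °C; then 17 and 18, PhMe, 0 °C to rt
Reagents that add atoms: 3-methylbut-2-enoic acid, CC(C)=CC(=O)O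
Why: Mitsunobu esterification: SN2 displacement of the oxyphosphonium group by the carboxylate inverts C3 and installs the senecioate in the required 3α (3R, equatorial) configuration in one operation. Premixing the phosphine and the azodicarboxylate keeps free azo compound away from the ring B diene.

Step 11
Reactants: 19 11,12,13-trinor-10βH-eremophila-6,8-dien-3α-yl 3-methylbut-2-enoate
Product: 20 8β,9β-dihydroxy-11,12,13-trinor-10βH-eremophil-6-en-3α-yl 3-methylbut-2-enoate
Conditions: OsO4 (2 mol %), NMO (1.1 equiv), acetone–H2O, 0 °C; Na2SO3
Reagents that add atoms: osmium tetroxide, O=[Os](=O)(=O)=O; N-methylmorpholine N-oxide, C[N+]1([O-])CCOCC1; water, O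
Why: Upjohn dihydroxylation: OsO4 should add to C8=C9, whose allylic neighbour C10 carries only hydrogen on the β face, rather than to C6=C7 beside the quaternary C5, and from the β face because the axial C5–C4 bond of ring A covers the α face of ring B. This sets the 9β oxygen (9R); the 8β hydroxyl is removed in the next step, and the electron-poor senecioate alkene is far less reactive than the diene.

Step 12
Reactants: 20 8β,9β-dihydroxy-11,12,13-trinor-10βH-eremophil-6-en-3α-yl 3-methylbut-2-enoate
Product: 21 9β-hydroxy-8-oxo-11,12,13-trinor-10βH-eremophil-6-en-3α-yl 3-methylbut-2-enoate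
Conditions: MnO2 (activated, excess), CH2Cl2, rt
Reagents that add atoms: none
Why: Chemoselective allylic oxidation: only the C8 hydroxyl is allylic (to C6=C7) and is oxidised to the enone; the C9 hydroxyl stays.

Step 13
Reactants: 21 9β-hydroxy-8-oxo-11,12,13-trinor-10βH-eremophil-6-en-3α-yl 3-methylbut-2-enoate
Product: 22 8-oxo-9β-(triethylsilyloxy)-11,12,13-trinor-10βH-eremophil-6-en-3α-yl 3-methylbut-2-enoate
Conditions: Et3SiCl, imidazole, DMF, 0 °C to rt
Reagents that add atoms: chlorotriethylsilane, CC[Si](Cl)(CC)CC
Why: Silylation of the secondary C9 hydroxyl protects the α-ketol from iodine, aqueous base, palladium and copper hydride. The triethylsilyl ether can later be removed under mild buffered fluoride.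

Step 14
Reactants: 22 8-oxo-9β-(triethylsilyloxy)-11,12,13-trinor-10βH-eremophil-6-en-3α-yl 3-methylbut-2-enoate
Product: 23 7-iodo-8-oxo-9β-(triethylsilyloxy)-11,12,13-trinor-10βH-eremophil-6-en-3α-yl 3-methylbut-2-enoate
Conditions: I2, pyridine–CH2Cl2, 0 °C to rt
Reagents that add atoms: iodine, II
Why: α-Iodination of the enone by reversible addition of pyridine to C6, iodination of the enolate at C7 and elimination. The β,β-disubstituted senecioate cannot react by this pathway.

Step 15
Reactants: 23 7-iodo-8-oxo-9β-(triethylsilyloxy)-11,12,13-trinor-10βH-eremophil-6-en-3α-yl 3-methylbut-2-enoate; 24 4,4,5,5-tetramethyl-2-(prop-1-en-2-yl)-1,3,2-dioxaborolane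
Product: 25 8-oxo-9β-(triethylsilyloxy)-10βH-eremophila-6,11-dien-3α-yl 3-methylbut-2-enoate
Conditions: PdCl2(dppf) (5 mol %), K3PO4, THF–H2O, 45 °C
Reagents that add atoms: 4,4,5,5-tetramethyl-2-(prop-1-en-2-yl)-1,3,2-dioxaborolane, CC(=C)B1OC(C)(C)C(C)(C)O1
Why: Suzuki–Miyaura coupling of the 2-iodoenone with the isopropenyl boronate forms C7–C11 and brings in C11–C13. The isopropenyl group enters only after all oxidations are over.

Step 16
Reactants: 25 8-oxo-9β-(triethylsilyloxy)-10βH-eremophila-6,11-dien-3α-yl 3-methylbut-2-enoate
Product: 26 8-oxo-9β-(triethylsilyloxy)-10βH-eremophil-11-en-3α-yl 3-methylbut-2-enoate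
Conditions: [(Ph3P)CuH]6, H2O, PhMe, 0 °C to rt
Reagents that add atoms: none
Why: Conjugate reduction: hydride adds to C6 and water protonates the resulting dienolate at its α carbon C7, the kinetic site, which keeps the isopropenyl double bond out of conjugation. Protonation along the axial direction on the α face gives the chair with the isopropenyl group equatorial (7β, 7R), which is also the thermodynamically favoured epimer. The β,β-disubstituted senecioate is reduced far more slowly than the enone.

Step 17
Reactants: 26 8-oxo-9β-(triethylsilyloxy)-10βH-eremophil-11-en-3α-yl 3-methylbut-2-enoate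
Product: 27 9β-hydroxy-8-oxo-10βH-eremophil-11-en-3α-yl 3-methylbut-2-enoate
Conditions: HF·pyridine, pyridine, THF, 0 °C
Reagents that add atoms: none
Why: Fluoride-mediated cleavage of the Si–O bond under buffered, weakly acidic conditions that neither epimerise C7 nor move the isopropenyl double bond.

Step 18
Reactants: 27 9β-hydroxy-8-oxo-10βH-eremophil-11-en-3α-yl 3-methylbut-2-enoate; 28 (Z)-2-methylbut-2-enoic acid (angelic acid)
Product: 30 (3R,4R,5R,7R,9R,10S)-9β-[(Z)-2-methylbut-2-enoyloxy]-3α-(3-methylbut-2-enoyloxy)-10βH-eremophil-11-en-8-one (CNP0164025.2), via mixed anhydride 29 (not isolated)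
Conditions: 28, 2,4,6-Cl3C6H2COCl, Et3N, PhMe, rt; then 27, PhMe, 70 °C
Reagents that add atoms: (Z)-2-methylbut-2-enoic acid, C/C=C(/C)C(=O)O
Why: Yamaguchi-type esterification through mixed anhydride 29: the alcohol attacks the less hindered angeloyl carbonyl. Leaving out nucleophilic catalysts such as DMAP is what preserves the Z geometry of the angelate.

## Compound list

1 | benzoic acid | O=C(O)c1ccccc1 | starting material
2 | iodomethane | CI | starting material
3 | 1-methylcyclohexa-2,5-diene-1-carboxylic acid | CC1(C(=O)O)C=CCC=C1 | intermediate
4 | (trimethylsilyl)diazomethane | C[Si](C)(C)C=[N+]=[N-] | starting material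
5 | 1-methylcyclohexa-2,5-diene-1-carbonyl chloride | CC1(C(=O)Cl)C=CCC=C1 | intermediate (not isolated)
6 | 2-diazo-1-(1-methylcyclohexa-2,5-dien-1-yl)ethan-1-one | CC1(C(=O)C=[N+]=[N-])C=CCC=C1 | intermediate
7 | N,O-dimethylhydroxylamine hydrochloride | CNOC.Cl | starting material
8 | 2-(1-methylcyclohexa-2,5-dien-1-yl)ethen-1-one (ketene) | CC1(C=C=O)C=CCC=C1 | intermediate (not isolated)
9 | N-methoxy-N-methyl-2-(1-methylcyclohexa-2,5-dien-1-yl)acetamide | CC1(CC(=O)N(C)OC)C=CCC=C1 | intermediate
10 | ethynylmagnesium bromide | C#C[Mg]Br | starting material
11 | 1-(1-methylcyclohexa-2,5-dien-1-yl)but-3-yn-2-one | CC1(CC(=O)C#C)C=CCC=C1 | intermediate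
12 | (Z)-4-iodo-1-(1-methylcyclohexa-2,5-dien-1-yl)but-3-en-2-one | CC1(CC(=O)/C=C\I)C=CCC=C1 | intermediate
13 | (4aS,8aS)-8a-methyl-1,8a-dihydronaphthalen-2(4aH)-one (11,12,13,15-tetranor-10βH-eremophila-1,6,8-trien-3-one) | C1=C[C@@]2(C)[C@H](C=CC(=O)C2)C=C1 | intermediate
14 | lithium dienolate of 13 (O–Li on C3, C3=C4 and C1=C2) | C1=C[C@@]2(C)[C@H](C=CC(O[Li])=C2)C=C1 | intermediate (not isolated)
15 | (1R,4aS,8aS)-1,8a-dimethyl-1,8a-dihydronaphthalen-2(4aH)-one (11,12,13-trinor-10βH-eremophila-1,6,8-trien-3-one) | C1=C[C@@]2(C)[C@H](C=CC(=O)[C@@H]2C)C=C1 | intermediate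
16 | 11,12,13-trinor-10βH-eremophila-6,8-dien-3-one | C1=C[C@@]2(C)[C@H](CCC(=O)[C@@H]2C)C=C1 | intermediate
17 | 11,12,13-trinor-10βH-eremophila-6,8-dien-3β-ol | C1=C[C@@]2(C)[C@H](CC[C@H](O)[C@@H]2C)C=C1 | intermediate
18 | 3-methylbut-2-enoic acid (senecioic acid) | CC(C)=CC(=O)O | starting material
19 | 11,12,13-trinor-10βH-eremophila-6,8-dien-3α-yl 3-methylbut-2-enoate | C1=C[C@@]2(C)[C@H](CC[C@@H](OC(=O)C=C(C)C)[C@@H]2C)C=C1 | intermediate
20 | 8β,9β-dihydroxy-11,12,13-trinor-10βH-eremophil-6-en-3α-yl 3-methylbut-2-enoate | C1=C[C@@]2(C)[C@H](CC[C@@H](OC(=O)C=C(C)C)[C@@H]2C)[C@@H](O)[C@H]1O | intermediate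
21 | 9β-hydroxy-8-oxo-11,12,13-trinor-10βH-eremophil-6-en-3α-yl 3-methylbut-2-enoate | C1=C[C@@]2(C)[C@H](CC[C@@H](OC(=O)C=C(C)C)[C@@H]2C)[C@@H](O)C1=O | intermediate
22 | 8-oxo-9β-(triethylsilyloxy)-11,12,13-trinor-10βH-eremophil-6-en-3α-yl 3-methylbut-2-enoate | C1=C[C@@]2(C)[C@H](CC[C@@H](OC(=O)C=C(C)C)[C@@H]2C)[C@@H](O[Si](CC)(CC)CC)C1=O | intermediate
23 | 7-iodo-8-oxo-9β-(triethylsilyloxy)-11,12,13-trinor-10βH-eremophil-6-en-3α-yl 3-methylbut-2-enoate | IC1=C[C@@]2(C)[C@H](CC[C@@H](OC(=O)C=C(C)C)[C@@H]2C)[C@@H](O[Si](CC)(CC)CC)C1=O | intermediate
24 | 4,4,5,5-tetramethyl-2-(prop-1-en-2-yl)-1,3,2-dioxaborolane | CC(=C)B1OC(C)(C)C(C)(C)O1 | starting material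
25 | 8-oxo-9β-(triethylsilyloxy)-10βH-eremophila-6,11-dien-3α-yl 3-methylbut-2-enoate | C=C(C)C1=C[C@@]2(C)[C@H](CC[C@@H](OC(=O)C=C(C)C)[C@@H]2C)[C@@H](O[Si](CC)(CC)CC)C1=O | intermediate
26 | 8-oxo-9β-(triethylsilyloxy)-10βH-eremophil-11-en-3α-yl 3-methylbut-2-enoate | C=C(C)[C@H]1C[C@@]2(C)[C@H](CC[C@@H](OC(=O)C=C(C)C)[C@@H]2C)[C@@H](O[Si](CC)(CC)CC)C1=O | intermediate
27 | 9β-hydroxy-8-oxo-10βH-eremophil-11-en-3α-yl 3-methylbut-2-enoate | C=C(C)[C@H]1C[C@@]2(C)[C@H](CC[C@@H](OC(=O)C=C(C)C)[C@@H]2C)[C@@H](O)C1=O | intermediate
28 | (Z)-2-methylbut-2-enoic acid (angelic acid) | C/C=C(/C)C(=O)O | starting material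
29 | (Z)-2-methylbut-2-enoic 2,4,6-trichlorobenzoic anhydride | C/C=C(/C)C(=O)OC(=O)c1c(Cl)cc(Cl)cc1Cl | intermediate (not isolated)
30 | (3R,4R,5R,7R,9R,10S)-9β-[(Z)-2-methylbut-2-enoyloxy]-3α-(3-methylbut-2-enoyloxy)-10βH-eremophil-11-en-8-one | C=C(C)[C@H]1C[C@@]2(C)[C@H](CC[C@@H](OC(=O)C=C(C)C)[C@@H]2C)[C@@H](OC(=O)/C(C)=C\C)C1=O | target

## Step count and least certain steps

Total step count: 18. Longest linear sequence: 18 steps, from benzoic acid 1 to 30.

**Step 6 (key step).** Three processes threaten it. Incomplete removal of iodide from palladium opens a neutral pathway with partial dissociation of one phosphine arm, which erodes the selection between the enantiotopic alkenes. Z/E isomerisation of the iodoenone or of the alkenylpalladium species before insertion stops the cyclisation. Enolisation of the product toward C10, whose hydrogen is doubly allylic and vinylogous to the ketone, would erase the ring-fusion configuration. The fallback replaces the iodide by a triflate, which ionises from palladium without a silver salt. It sets out from amide 9: MeMgBr gives the methyl ketone 1-(1-methylcyclohexa-2,5-dien-1-yl)propan-2-one F1. Claisen formylation (HCO2Et, NaH) occurs at the methyl group, the methylene being neopentyl, and gives the hydroxymethylene ketone (Z)-4-hydroxy-1-(1-methylcyclohexa-2,5-dien-1-yl)but-3-en-2-one F2. O-Sulfonylation of its chelated sodium enolate with Tf2O at −78 °C gives the (Z)-enol triflate F3. Cyclisation of F3 with Pd(OAc)2, (S)-BINAP and K2CO3 in toluene returns to 13.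

**Step 7.** The facial discrimination at C4 may be poor, or iodomethane may prefer the α face, because the β face carries the C14 methyl right next to the reacting carbon while the α face carries the C5–C6 bond of ring B. Proton exchange between product and enolate could also lead to a second methylation. The fallback introduces C15 as a methylene group and sets C4 by protonation, so the proton takes the face an electrophile prefers and the methyl group ends on the other. It sets out from 13 through enolate 14: dimethylmethyleneiminium iodide gives the 4-(dimethylaminomethyl) ketone F4. Quaternisation with MeI and elimination with NaHCO3 give the 4-methylene trienone F5. [(Ph3P)CuH]6 with water reduces both conjugated C=C bonds, with protonation of the C3–C4 enolate at C4, and the route is rejoined at 16.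

**Step 10.** The axial oxyphosphonium intermediate has antiperiplanar hydrogens on C2 and C4 and may eliminate instead of being displaced; the carboxylate of a weakly acidic unsaturated acid is a slow nucleophile at the hindered C3; and any free azodicarboxylate can add to the ring B diene. The fallback separates inversion from acylation. It sets out from 17: Mitsunobu reaction with 4-nitrobenzoic acid (more acidic partner, less basic carboxylate) gives the 3α 4-nitrobenzoate F6. Methanolysis (K2CO3, MeOH) gives the 3α alcohol F7, and carbodiimide esterification with 18 (EDC·HCl, DMAP, CH2Cl2) returns to 19.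

**Step 11.** The two ring B alkenes are distinguished only by sterics (angular hydrogen versus angular methyl beside the alkene), so osmylation at C6=C7, or a second osmylation of the ene-diol as conversion is pushed, may cut into the yield; in the following step the cis-glycol may also undergo C–C cleavage on MnO2. The fallback relies on the same steric bias for site selection and does not improve it, but it avoids a free glycol altogether and stops cleanly at mono-oxidation. It sets out from 19: buffered mCPBA (NaHCO3, CH2Cl2, 0 °C) gives the 8β,9β-epoxide F8, whose remaining alkene is deactivated. Oxidative opening with dimethyl sulfoxide and BF3·OEt2, then iPr2NEt, attacks the allylic C8 and gives the α-hydroxy enone directly, rejoining the route at 21 and skipping 20.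

**Step 16.** The axial α trajectory at C7 runs 1,3 to the axial C5–C4 bond, so the proton may instead enter from the open β face and give the 7-epimer; protonation at the terminal carbon of the dienolate, or later base contact, would move the isopropenyl double bond into conjugation. The fallback switches from kinetic protonation to thermodynamic control. It sets out from the 7α-isopropenyl epimer F9: brief equilibration with catalytic DBU in toluene at 0 °C to rt is stopped before double-bond migration becomes significant. Because only the 7β epimer has all ring B substituents equatorial, the equilibrium should lie on the side of 26, where the route is rejoined.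

**Step 18.** Acylation of the hindered α-ketol is slow, and prolonged heating with amine may cause Z to E isomerisation of the angeloyl group, enolisation at C7 with migration of the isopropenyl double bond, or transposition of the α-ketol. The fallback changes the order of events so that the acylation is done on a substrate without an epimerisable C7. It sets out from 25: HF·pyridine gives the 9β-hydroxy dienone F10, and acylation with mixed anhydride 29 gives the 9β-angeloyloxy dienone F11. Conjugate reduction with [(Ph3P)CuH]6 and water, in which the enone should react faster than the two trisubstituted enoates, leads directly to 30.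

## Further compounds

F1 | step 6 | 1-(1-methylcyclohexa-2,5-dien-1-yl)propan-2-one | CC(=O)CC1(C)C=CCC=C1
F2 | step 6 | (Z)-4-hydroxy-1-(1-methylcyclohexa-2,5-dien-1-yl)but-3-en-2-one | CC1(CC(=O)/C=C\O)C=CCC=C1
F3 | step 6 | (Z)-4-(1-methylcyclohexa-2,5-dien-1-yl)-3-oxobut-1-en-1-yl trifluoromethanesulfonate | CC1(CC(=O)/C=C\OS(=O)(=O)C(F)(F)F)C=CCC=C1
F4 | step 7 | (4aS,8aS)-1-[(dimethylamino)methyl]-8a-methyl-1,8a-dihydronaphthalen-2(4aH)-one (both C1 epimers) | C1=C[C@@]2(C)[C@H](C=CC(=O)C2CN(C)C)C=C1
F5 | step 7 | (4aS,8aS)-8a-methyl-1-methylidene-1,8a-dihydronaphthalen-2(4aH)-one | C1=C[C@@]2(C)[C@H](C=CC(=O)C2=C)C=C1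
F6 | step 10 | 11,12,13-trinor-10βH-eremophila-6,8-dien-3α-yl 4-nitrobenzoate | C1=C[C@@]2(C)[C@H](CC[C@@H](OC(=O)c3ccc(cc3)[N+](=O)[O-])[C@@H]2C)C=C1
F7 | step 10 | 11,12,13-trinor-10βH-eremophila-6,8-dien-3α-ol | C1=C[C@@]2(C)[C@H](CC[C@@H](O)[C@@H]2C)C=C1
F8 | step 11 | 8β,9β-epoxy-11,12,13-trinor-10βH-eremophil-6-en-3α-yl 3-methylbut-2-enoate | C1=C[C@@]2(C)[C@H](CC[C@@H](OC(=O)C=C(C)C)[C@@H]2C)[C@H]3O[C@@H]13
F9 | step 16 | 8-oxo-9β-(triethylsilyloxy)-7-epi-10βH-eremophil-11-en-3α-yl 3-methylbut-2-enoate (7α-isopropenyl) | C=C(C)[C@@H]1C[C@@]2(C)[C@H](CC[C@@H](OC(=O)C=C(C)C)[C@@H]2C)[C@@H](O[Si](CC)(CC)CC)C1=O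
F10 | step 18 | 9β-hydroxy-8-oxo-10βH-eremophila-6,11-dien-3α-yl 3-methylbut-2-enoate | C=C(C)C1=C[C@@]2(C)[C@H](CC[C@@H](OC(=O)C=C(C)C)[C@@H]2C)[C@@H](O)C1=O
F11 | step 18 | 9β-[(Z)-2-methylbut-2-enoyloxy]-8-oxo-10βH-eremophila-6,11-dien-3α-yl 3-methylbut-2-enoate | C=C(C)C1=C[C@@]2(C)[C@H](CC[C@@H](OC(=O)C=C(C)C)[C@@H]2C)[C@@H](OC(=O)/C(C)=C\C)C1=O
A1 | alternative 1 | (2E,6E)-farnesyl diphosphate | CC(C)=CCC/C(C)=C/CC/C(C)=C/COP(=O)(O)OP(=O)(O)O
A2 | alternative 1 | (+)-aristolochene | C=C(C)[C@@H]1C[C@@]2(C)C(CCC[C@@H]2C)=CC1
A3 | alternative 2 | 3,3-dimethoxy-5,6-dimethyl-2-vinylbicyclo[2.2.2]oct-5-en-2-ol (vinyl group syn to the alkene bridge) | C=C[C@]1(O)C(OC)(OC)[C@H]2CC[C@@H]1C(C)=C2C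
A4 | alternative 2 | 9,9-dimethoxy-11,12,13-trinor-10βH-eremophil-3-en-8-one | O=C1CC[C@@]2(C)[C@H](CCC=C2C)C1(OC)OC
A5 | alternative 3 | (S)-3-methyl-5-(prop-1-en-2-yl)cyclohex-2-en-1-one | C=C(C)[C@H]1CC(C)=CC(=O)C1
A6 | alternative 3 | (Z)-3-(tert-butyldimethylsilyloxy)penta-1,3-diene | C=C/C(O[Si](C)(C)C(C)(C)C)=C/C
A7 | alternative 3 | 3-(tert-butyldimethylsilyloxy)-4-epi-10βH-eremophila-2,11-dien-9-one | C=C(C)[C@H]1C[C@@]2(C)[C@H](CC=C(O[Si](C)(C)C(C)(C)C)[C@H]2C)C(=O)C1
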